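A direct plan would build ring A by a light-driven Wolff/Danheiser benzannulation of diazo enone A1 with the silyl-protected methoxyalkyne A2 to phenol A3, would then close ring B by acetal hydrolysis and a Wittig lactonisation to coumarin A4, and would finish the C8 chain through ketone A5 and 1,2-dione A6 before a last enolate O-acylation.
Its weakest parts would be:
1. The chain at C8 would enter as a protected carbinol, so silylation, desilylation, Dess–Martin oxidation (to A5) and Riley oxidation (to A6) would be four operations that form no bond of the skeleton.
2. The Riley oxidation at 100 °C and the O-acylation of a tetrasubstituted enolate would come last, so over-oxidation, attack of the base on the lactone and C-acylation would all fall on the most advanced material.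
3. The run-up would be long for what the benzannulation gives: two steps each to A1 and A2, a cascade through several ketenes that the phenol formed can intercept, and ring A only, so that ring B costs two more steps.

**Retrosynthetic overview**
The chain C8–C1′(=O)–C2′(O-senecioyl)=C3′Me2 is read as an oxidised tertiary propargylic ester, C8–C1′≡C2′–C3′Me2–O-senecioyl: gold-catalysed oxygen transfer to C1′ with a 1,2-shift of the senecioyloxy group from C3′ to C2′ forms the C1′=O, C2′–O and C2′=C3′ bonds in one operation.
The alkyne is joined to C8 by a Sonogashira coupling (C8–C1′) with 2-methylbut-3-yn-2-ol, and the senecioyl group is placed on the tertiary alcohol, from where it migrates.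
Ring A is bought with an iodine atom between its two oxygen atoms; ring B is closed first, by a gold-catalysed 6-endo hydroarylation of the aryl propiolate (C4–C4a), so the only ring closure is an isomerisation and no benzannulation is needed.
The design needs no protecting group, no carbinol or CH2 oxidation and no enolate: the ketone oxygen comes from an N-oxide and the enol ester from within the molecule, at room temperature in the last of five steps.

Key step: step 5

Assumption: 2-iodo-3-methoxyphenol 1 is taken as a catalogue building block; its iodine atom, flanked by the two oxygen atoms, becomes the coupling site at C8. The target has no stereocentre, and its only alkene geometry (C3=C4) is fixed by ring B.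

Step 1
Reactants: 1 2-iodo-3-methoxyphenol; 2 prop-2-ynoic acid (propiolic acid)
Product: 4 2-iodo-3-methoxyphenyl prop-2-ynoate, via O-acylisourea 3 (not isolated)
Conditions: DCC, DMAP (2 mol%), CH2Cl2, 0 °C
Reagents that add atoms: N,N'-dicyclohexylcarbodiimide C(=NC1CCCCC1)=NC1CCCCC1 (its atoms stand only in 3)
Why: Steglich-type carbodiimide esterification through the O-acylisourea; the low temperature and the small amount of DMAP should keep the phenol from adding to the triple bond of the propiolate.

Step 2
Reactants: 4 2-iodo-3-methoxyphenyl prop-2-ynoate
Product: 5 8-iodo-7-methoxy-2H-chromen-2-one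
Conditions: [(t-Bu)2(2-biphenylyl)P]Au(NCMe)SbF6 (3 mol%), dry ClCH2CH2Cl, rt to 60 °C
Reagents that add atoms: none
Why: Gold-catalysed intramolecular hydroarylation of an aryl alkynoate, a known coumarin synthesis: monovalent gold activates the ynoate, the ring carbon para to the methoxy group (the only free position ortho to the ester oxygen, since iodine holds the other) attacks the terminal alkyne carbon in a 6-endo-dig Friedel–Crafts closure (C4–C4a), and protodeauration leaves the cis C3=C4 bond of ring B.

Step 3
Reactants: 5 8-iodo-7-methoxy-2H-chromen-2-one; 6 2-methylbut-3-yn-2-ol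
Product: 7 8-(3-hydroxy-3-methylbut-1-yn-1-yl)-7-methoxy-2H-chromen-2-one
Conditions: Pd(PPh3)2Cl2 (3 mol%), CuI (6 mol%), Et3N, THF, degassed, rt to 40 °C
Reagents that add atoms: none
Why: Sonogashira coupling; zerovalent palladium should insert into the C8–I bond readily even between two ortho oxygen substituents, the tertiary propargylic alcohol is a standard alkyne partner, and triethylamine does not open the lactone.

Step 4
Reactants: 7 8-(3-hydroxy-3-methylbut-1-yn-1-yl)-7-methoxy-2H-chromen-2-one; 8 3-methylbut-2-enoyl chloride (senecioyl chloride)
Product: 10 4-(7-methoxy-2-oxo-2H-chromen-8-yl)-2-methylbut-3-yn-2-yl 3-methylbut-2-enoate, via lithium alkoxide 9 (not isolated)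
Conditions: LiN(SiMe3)2 (1.05 equiv), THF, −78 °C; then 8 (1.2 equiv), −78 to 0 °C
Reagents that add atoms: lithium bis(trimethylsilyl)amide [Li]N([Si](C)(C)C)[Si](C)(C)C (its lithium stands only in 9)
Why: O-acylation of a preformed lithium tert-alkoxide by an acid chloride, the usual way to esters of hindered tertiary alcohols; without an amine base the vinylketene path that would move the senecioyl double bond out of conjugation is avoided, and the hindered amide base should deprotonate the OH group without adding to the lactone.

Step 5
Reactants: 10 4-(7-methoxy-2-oxo-2H-chromen-8-yl)-2-methylbut-3-yn-2-yl 3-methylbut-2-enoate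
Product: 11 kimcuongin
Conditions: IPrAuNTf2 (5 mol%; IPr = 1,3-bis(2,6-diisopropylphenyl)imidazol-2-ylidene), 8-methylquinoline N-oxide (2 equiv), 4 Å molecular sieves, ClCH2CH2Cl, rt
Reagents that add atoms: 8-methylquinoline N-oxide Cc1cccc2ccc[n+]([O-])c12
Why: The gold-bound alkyne of 10 should be attacked by the N-oxide oxygen at C1′, and loss of 8-methylquinoline from the vinylgold adduct gives a gold-bound α-oxo carbene at C2′. The carbonyl oxygen of the neighbouring senecioate then adds to the carbene carbon, and the five-membered dioxolanylium intermediate opens at the C3′–O bond, so that the acyloxy group ends on C2′, the C2′=C3′ bond forms and the catalyst is released. The closest known reaction type is the gold-catalysed N-oxide oxidation of propargylic carboxylates with 1,2-acyloxy migration to α-acyloxy enones, here on a tertiary ester, so no 1,2-hydride shift can compete. No ring of the target is closed (the dioxolanylium ring is transient), and no stereocentre or alkene geometry arises because C3′ carries two methyl groups. The step needs oxygen delivery to C1′ and not to C2′, which the substrate secures twice: positive charge at C1′ is stabilised by the aryl ring with its C7 methoxy group, and charge at C2′ is disfavoured by the inductive pull of the C3′–O ester. It also needs the N-oxide to outrun the 1,3-acyloxy shift to the allenyl ester, which is addressed by N-oxide in excess from the start, a donor carbene ligand on gold and the expected reversibility of that shift under the same catalyst; all intermediates stay bound to gold, both positions ortho to the alkyne are substituted so no cyclisation onto the arene can occur, and the lactone, the methyl ether and the conjugated ester should be inert to monovalent gold and to the hindered, weakly basic 8-methylquinoline.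

**Compound list**
1 | 2-iodo-3-methoxyphenol | COc1cccc(O)c1I | starting material
2 | prop-2-ynoic acid (propiolic acid) | C#CC(=O)O | starting material
3 | O-propioloyl-N,N'-dicyclohexylisourea | C#CC(=O)OC(=NC1CCCCC1)NC1CCCCC1 | intermediate
4 | 2-iodo-3-methoxyphenyl prop-2-ynoate | COc1cccc(OC(=O)C#C)c1I | intermediate
5 | 8-iodo-7-methoxy-2H-chromen-2-one | COc1ccc2ccc(=O)oc2c1I | intermediate
6 | 2-methylbut-3-yn-2-ol | CC(C)(O)C#C | starting material
7 | 8-(3-hydroxy-3-methylbut-1-yn-1-yl)-7-methoxy-2H-chromen-2-one | COc1ccc2ccc(=O)oc2c1C#CC(C)(C)O | intermediate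
8 | 3-methylbut-2-enoyl chloride | CC(C)=CC(=O)Cl | starting material
9 | lithium 4-(7-methoxy-2-oxo-2H-chromen-8-yl)-2-methylbut-3-yn-2-olate | COc1ccc2ccc(=O)oc2c1C#CC(C)(C)[O-].[Li+] | intermediate
10 | 4-(7-methoxy-2-oxo-2H-chromen-8-yl)-2-methylbut-3-yn-2-yl 3-methylbut-2-enoate | COc1ccc2ccc(=O)oc2c1C#CC(C)(C)OC(=O)C=C(C)C | intermediate
11 | kimcuongin, 1-(7-methoxy-2-oxo-2H-chromen-8-yl)-3-methyl-1-oxobut-2-en-2-yl 3-methylbut-2-enoate | COc1ccc2ccc(=O)oc2c1C(=O)C(OC(=O)C=C(C)C)=C(C)C | target

Total step count: 5. Longest linear sequence: 5 steps (1 to 11 through 4, 5, 7 and 10).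

**Steps most likely to fail**

Step 5 (key step). The oxygen transfer may lose to the gold-catalysed 1,3-acyloxy shift that turns 10 into an allenyl ester, the tertiary ester may ionise, or the carbene may be oxidised a second time. The fallback sets out from 5, 6 and 8 and comes back at 11: the oxidative acyloxy shift is moved to a terminal alkyne, where the 1,2-shift is the preferred path, and the aryl–C1′ bond is made afterwards. Alcohol 6 would be deprotonated (n-BuLi, THF, −78 °C) to lithium 2-methylbut-3-yn-2-olate F1 and acylated with 8 to 2-methylbut-3-yn-2-yl 3-methylbut-2-enoate F2. IPrAuNTf2 (cat.) with Ph2SO in CH2Cl2 at rt should then give 3-methyl-2-[(3-methylbut-2-enoyl)oxy]but-2-enal F3, by the known 1,2-acyloxy shift of a terminal tertiary propargylic ester to a vinyl gold carbenoid and its oxidation by the sulfoxide. Iodine–magnesium exchange on 5 (i-PrMgCl·LiCl, THF, −40 °C) would give (7-methoxy-2-oxo-2H-chromen-8-yl)magnesium chloride F4. Its addition to F3, quenched cold with AcOH to forestall acyl transfer to the new alkoxide, would give 8-{1-hydroxy-3-methyl-2-[(3-methylbut-2-enoyl)oxy]but-2-en-1-yl}-7-methoxy-2H-chromen-2-one F5 (racemic), and Dess–Martin oxidation of F5 in CH2Cl2 would give 11.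

Step 2. The Friedel–Crafts closure may be slow on a ring that iodine deactivates, so that hydration or oligomerisation of the propiolate takes over. The fallback sets out from 1 and comes back at 5: ring B would be closed by olefination instead of hydroarylation. Casnati–Skattebøl ortho-formylation of 1 (MgCl2, Et3N, paraformaldehyde, MeCN, reflux; only one ortho position is free) would give 2-hydroxy-3-iodo-4-methoxybenzaldehyde F6. (Triphenylphosphoranylidene)ketene in toluene at 110 °C would acylate the phenol to 6-formyl-2-iodo-3-methoxyphenyl (triphenylphosphoranylidene)acetate F7, whose intramolecular Wittig reaction gives 5.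

Step 4. Acylation of the crowded tertiary alkoxide may be slow, leaving room for loss of conjugation in the senecioyl group through a vinylketene or for attack of the alkoxide on the lactone. The fallback sets out from 5 and comes back at 10: the ester would be made on the small alkyne before the coupling, that is, Sonogashira coupling of 5 (Pd(PPh3)2Cl2, CuI, Et3N, THF, rt) with 2-methylbut-3-yn-2-yl 3-methylbut-2-enoate F2, prepared from 6 and 8 as described under step 5.

**Further compounds**
F1 | step 5 | lithium 2-methylbut-3-yn-2-olate | CC(C)([O-])C#C.[Li+]
F2 | step 5 | 2-methylbut-3-yn-2-yl 3-methylbut-2-enoate | C#CC(C)(C)OC(=O)C=C(C)C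
F3 | step 5 | 3-methyl-2-[(3-methylbut-2-enoyl)oxy]but-2-enal | O=CC(OC(=O)C=C(C)C)=C(C)C
F4 | step 5 | (7-methoxy-2-oxo-2H-chromen-8-yl)magnesium chloride | COc1ccc2ccc(=O)oc2c1[Mg]Cl
F5 | step 5 | 8-{1-hydroxy-3-methyl-2-[(3-methylbut-2-enoyl)oxy]but-2-en-1-yl}-7-methoxy-2H-chromen-2-one (racemic) | COc1ccc2ccc(=O)oc2c1C(O)C(OC(=O)C=C(C)C)=C(C)C
F6 | step 2 | 2-hydroxy-3-iodo-4-methoxybenzaldehyde | COc1ccc(C=O)c(O)c1I
F7 | step 2 | 6-formyl-2-iodo-3-methoxyphenyl (triphenylphosphoranylidene)acetate | COc1ccc(C=O)c(OC(=O)C=P(c2ccccc2)(c2ccccc2)c2ccccc2)c1I
F0 | step 4 | none | none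
A1 | direct plan | (E)-1-diazo-5,5-dimethoxypent-3-en-2-one | COC(OC)/C=C/C(=O)C=[N+]=[N-]
A2 | direct plan | tert-butyl[(1-methoxy-5-methylhex-1-yn-3-yl)oxy]dimethylsilane (racemic) | COC#CC(CC(C)C)O[Si](C)(C)C(C)(C)C
A3 | direct plan | 2-(dimethoxymethyl)-5-methoxy-6-[1-(tert-butyldimethylsilyloxy)-3-methylbutyl]phenol (racemic) | COC(OC)c1ccc(OC)c(C(CC(C)C)O[Si](C)(C)C(C)(C)C)c1O
A4 | direct plan | 8-[1-(tert-butyldimethylsilyloxy)-3-methylbutyl]-7-methoxy-2H-chromen-2-one (racemic) | COc1ccc2ccc(=O)oc2c1C(CC(C)C)O[Si](C)(C)C(C)(C)C
A5 | direct plan | 7-methoxy-8-(3-methylbutanoyl)-2H-chromen-2-one | COc1ccc2ccc(=O)oc2c1C(=O)CC(C)C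
A6 | direct plan | 1-(7-methoxy-2-oxo-2H-chromen-8-yl)-3-methylbutane-1,2-dione | COc1ccc2ccc(=O)oc2c1C(=O)C(=O)C(C)C
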